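## Structural features

The target is a germacranolide: a ten-membered carbocycle (C1–C10) with a trans-fused α-methylene-γ-butyrolactone across C6–C7 (O6–C12, exocyclic C11=C13), a free hydroxyl on C8, a methacrylate on the C14 oxygen (C14 on C10) and an acetate on the C15 oxygen (C15 on C4). The ring contains two trisubstituted double bonds, C1=C10 and C4=C5, both cis within the ring and separated by the C2–C3 bridge. C6, C7 and C8 are three contiguous stereocentres (all R): O6 and C11 are syn and O6 and O8 anti along the C5–C9 chain, so H6 and H7 are trans and the 8-hydroxyl lies on the ring face of C11. Fragile elements are the α-methylene lactone and the methacrylate (Michael acceptors), the two primary allylic esters, the allylic lactone C6–O bond, the β-hydroxy lactone (which could relactonise to O8), and a medium-ring 1,5-diene that is prone to transannular reactions. The real difficulty is the combination: a ten-membered ring with two ring-cis trisubstituted alkenes, a stereotriad on the same ring, and two nearly identical allylic CH2O groups that must carry different acyl groups. The key step exploits two facts. C10=C1–C2–C3–C4=C5 becomes a cis,cis-cycloocta-1,5-diene once C6 and C9 are joined. The C6(O)–C7–C8(O) 1,3-dioxygenated stretch is what a ketene two-carbon unit (C7, C8) leaves when it is inserted into that C6–C9 bond.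

## Logic of the disconnections

33 ⇒ 28 (through 31 and 30). The two ester C–O bonds at O14 and O15 are cut, because neither acyl group would survive the enolate chemistry that precedes them. This leaves O15 as a TBS ether and O14 as a TBDPS ether, which can be removed in that order. The forward steps must acylate a primary allylic hydroxyl in the presence of the secondary 8-hydroxyl, twice.

28 ⇒ 27 ⇒ 22 + 23. The exocyclic C11=C13 bond is cut; the Michael acceptor is made last among the C–C bond formations. This simplifies the lactone to a plain butanolide. The forward step has to enolise the lactone at C11 in the presence of the free 8-hydroxyl.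

22 ⇒ 21. The C8–H bond is cut (ketone reduction). C8 then becomes a carbonyl that keeps C7 adjustable and comes directly from the ring expansion. The demand is face selection at C8 by a chiral reagent without β-elimination of the lactone oxygen.

21 ⇒ 19 (through 20). The O6–C12 lactone bond and the C6–H bond are cut. In 19, C6 is the alkenyl ketone of a 2-substituted 1,3-dione whose C7 epimerises freely, so one asymmetric transfer hydrogenation can set C6 and C7 together. Lactonisation while C8 is still a ketone fixes the lactone on O6 without ambiguity. The demand is hydride delivery to C6 rather than C8 and a syn C6/C7 relationship.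

19 ⇒ 17 + 18. The C7–C11 bond is cut; C7 is the doubly activated carbon of the 1,3-dione. The gain is an achiral, symmetrically functionalised ring. The demand is mono C-alkylation rather than O-alkylation.

17 ⇒ 14 (key). The C6–C9 bond is re-formed in the retrosynthetic sense: 17 is the retro-aldol product of a 3-siloxycyclobutanone fused to an eight-membered ring. The ten-membered ring with two ring-cis alkenes is thereby reduced to an eight-membered ring in which cis is the only option. The forward step must break the fusion bond (not C6–C7), protonate C9 (not C1) and remove the tertiary TMS ether without touching the primary silyl ethers.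

14 ⇒ 13 ⇒ 11 + 12. After two chlorines are restored, the C6–C7 and C8–C9 bonds are cut as a [2+2] cycloaddition of a ketene unit from 12. The demand is reaction at the enol ether bond C6=C9 of a cross-conjugated triene with C8 bonding to C9.

11 ⇒ 9. The O–Si bond of the enol ether is cut. The forward step needs kinetic deprotonation at C9, the only sp3 α-carbon of the ketone.

9 ⇒ 7 + 4 (through 8). The C10–C14 bond and the O14–Si bond are cut, so that the C14 arm is introduced after the ketone. This is the point where the design had to be repaired. 14 and 17 themselves are consistent in constitution, ring fusion and alkene geometry. In a diene carrying both CH2O arms, however, C2 and C6 are equivalent apart from the remote silyl groups, so an allylic oxidation cannot place the ketone relative to two different protecting groups. Keeping C10 as an enol triflate in 7 deactivates that side and marks it as the C14 side. The forward coupling must be mild enough that C10=C1 does not move into conjugation.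

7 ⇒ 6. The C6=O group is returned to CH2 (allylic oxidation). The demand is oxidation next to C5 of the electron-rich alkene and not next to the vinyl triflate.

6 ⇒ 5 ⇒ 3 + 4. The O15–Si and C4–C15 bonds are cut. The two triflates of 3 are homotopic, so the forward monocoupling is statistical and unreacted 3 is recycled.

3 ⇒ 1. The two C–O(triflyl) bonds are cut back to the diketone. The demand is double enolisation toward different bridges (1,5-diene, not 1,4-diene).

## Other disconnections considered

Alternative 1: The cut lies inside a six-carbon fragment: the C6–H bond and the O6–C12 lactone bond of A1, formed from the racemic keto diester A2 in which C7 sits between a ketone and an ester.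
- Forward key step: a ketoreductase with nicotinamide cofactor recycling reduces C6 of one rapidly equilibrating C7 epimer, and the new hydroxyl lactonises onto C12.
- In favour: enzymes of this class typically single out one of the four stereoisomers of an α-substituted β-keto ester, in water at ambient temperature, without tin, zinc or a ketene. In dependability of stereocontrol at C6/C7 this is better than step 12 of the chosen plan, where a metal catalyst must choose between two ketones of a flexible macrocycle. Both plans are equal in using a 1,3-dicarbonyl to make C7 epimerisable.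
- Against: A1 holds six of the fifteen skeletal carbons and none of the hard parts. The ten-membered ring, both ring-cis alkenes, C8 (still an ester carbon) and the C4–C5 bond remain, and the ring must still be closed by a macrocyclisation.
- Comparison: mechanistically this is the more conservative plan. Structurally the chosen plan delivers ring and alkene geometry from an eight-membered template in ten steps, and the fragment route is expected to need clearly more than eighteen steps overall.

Alternative 2: The cut is the C5–C6 ring bond together with O6–C12.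
- Forward key step: a C5 vinyl iodide, activated by divalent chromium with a nickel co-catalyst (Nozaki–Hiyama–Kishi reaction), adds to the C6 aldehyde. The C6 alkoxide then closes the lactone onto a C12 tert-butyl ester on mild acid work-up, giving A3.
- In favour: ring, C6 stereocentre and lactone arise in one operation, and the reaction tolerates silyl ethers and esters. C14 and C15 come from different fragments and are differentiated for free, which is better than steps 2–6 of the chosen plan. C7 and C8 are set in an open chain, which is better understood than steps 12 and 13.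
- Against: the C6 configuration is created during ring closure under 1,2-induction from C7 alone, and its sense in a strained ten-membered transition state is hard to predict. The closure needs high dilution and a large excess of a toxic chromium salt. Each ring-cis trisubstituted alkene, one as a geometrically pure vinyl iodide, needs its own stereoselective olefination.
- Comparison: A3 is still 11,13-dihydro and fully protected, so the end game is equal in length to that of the chosen plan; the total is expected to be longer.

Alternative 3: The cut is the C1=C10 double bond.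
- Forward key step: an intramolecular Horner–Wadsworth–Emmons reaction. A C10 phosphonoacetate carbanion (lithium salt and amine base, Masamune–Roush conditions, high dilution) adds to the C1 aldehyde and gives A4. The C6–C8 stereotriad is derived from D-arabinose A5.
- In favour: the absolute configuration comes from the chiral pool, which is better than any catalyst-controlled step of the chosen plan. The macrocyclic olefination is among the best-precedented ring closures. Its normal preference (ester trans to the β-substituent) coincides with the ring-cis geometry at C1=C10, so on that alkene it is equal to the chosen plan.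
- Against: A5 offers three contiguous C–O stereocentres, but C7 carries a carbon branch, so one oxygen must be exchanged for C11 with stereocontrol, besides chain extension at both ends. C4=C5 must be built separately. C14 emerges as a conjugated allyl ester that has to be reduced later without touching the γ-lactone.
- Comparison: the linear sequence is expected to be well above eighteen steps.

Key step: step 10

Remark: germacrane numbering is used throughout (ring C1–C10, C14 on C10, C15 on C4, C11–C13 on C7). Every ring C=C is cis within its ring, which reads E by the CIP rules wherever an exocyclic CH2O or triflate oxygen outranks the ring CH2. Compounds 13–15 are racemic and drawn as one enantiomer; 19 is racemic at C7 and epimerises freely.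

## Route

Step 1
Reactants: 1 cyclooctane-1,5-dione
Product: 3 cycloocta-1,5-diene-1,5-diyl bis(trifluoromethanesulfonate), via dilithium bis-enolate 2 (not isolated)
Conditions: LiN(iPr)2 (2.3 equiv), THF, −78 °C; PhNTf2 (2.4 equiv), −78 °C → rt
Reagents that add atoms: N-phenylbis(trifluoromethanesulfonimide), O=S(=O)(N(c1ccccc1)S(=O)(=O)C(F)(F)F)C(F)(F)F
Why: Double kinetic enolisation followed by O-sulfonylation (enol triflate formation). The second deprotonation is expected on the α-carbon remote from the first enolate unit, which gives the C2-symmetric 1,5-diene; the Cs-symmetric 1,4-diene is the likely by-product and is covered by a fallback.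

Step 2
Reactants: 3 cycloocta-1,5-diene-1,5-diyl bis(triflate); 4 (tributylstannyl)methanol
Product: 5 5-(hydroxymethyl)cycloocta-1,5-dien-1-yl trifluoromethanesulfonate
Conditions: Pd(PPh3)4 (5 mol %), LiCl (3 equiv), 1,4-dioxane, 80 °C; 4 (0.9 equiv); KF work-up
Reagents that add atoms: none
Why: Stille hydroxymethylation of an enol triflate; LiCl converts the vinylpalladium triflate into the chloride so that transmetallation can proceed. The two triflates are homotopic, so a deficit of 4 should give mainly monocoupling and unreacted 3 is recycled.

Step 3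
Reactants: 5 hydroxymethyl dienyl triflate
Product: 6 5-[(tert-butyldimethylsilyloxy)methyl]cycloocta-1,5-dien-1-yl trifluoromethanesulfonate
Conditions: TBSCl, imidazole, DMF, 0 °C → rt
Reagents that add atoms: tert-butyldimethylsilyl chloride, CC(C)(C)[Si](C)(C)Cl
Why: Imidazole-promoted silylation of a primary allylic alcohol; this oxygen becomes O15.

Step 4
Reactants: 6 silyl ether dienyl triflate
Product: 7 5-[(tert-butyldimethylsilyloxy)methyl]-7-oxocycloocta-1,5-dien-1-yl trifluoromethanesulfonate
Conditions: Rh2(cap)4 (dirhodium tetrakis(caprolactamate), 1 mol %), t-BuOOH (5 equiv), K2CO3, CH2Cl2, rt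
Reagents that add atoms: tert-butyl hydroperoxide, CC(C)(C)OO
Why: Catalytic allylic C–H oxidation by a tert-butylperoxyl radical chain. The triflate makes its own alkene electron-poor, so hydrogen abstraction should occur beside the electron-rich C4=C5 bond; there C6 gives the more substituted allyl radical and the β,β-disubstituted enone. The ketone is thereby placed on the TBS side only.

Step 5
Reactants: 7 enone triflate; 4 (tributylstannyl)methanol
Product: 8 7-(hydroxymethyl)-3-[(tert-butyldimethylsilyloxy)methyl]cycloocta-2,6-dien-1-one
Conditions: Pd2(dba)3 (2.5 mol %), P(2-furyl)3 (20 mol %), LiCl, NMP, 50 °C; KF work-up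
Reagents that add atoms: none
Why: Second Stille hydroxymethylation, now of the remaining enol triflate. The weakly donating phosphine allows neutral coupling at low temperature, so the β,γ double bond C10=C1 should not drift into conjugation with the C6 ketone.

Step 6
Reactants: 8 hydroxymethyl dienone
Product: 9 3-[(tert-butyldimethylsilyloxy)methyl]-7-[(tert-butyldiphenylsilyloxy)methyl]cycloocta-2,6-dien-1-one
Conditions: TBDPSCl, imidazole, CH2Cl2, 0 °C
Reagents that add atoms: tert-butyldiphenylsilyl chloride, CC(C)(C)[Si](Cl)(c1ccccc1)c1ccccc1
Why: Imidazole-promoted silylation. The more acid-stable group goes on O14 because a free C14 hydroxyl three carbons from the C6 (later C8) ketone could close to a furan.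

Step 7
Reactants: 9 dienone
Product: 11 1-(trimethylsilyloxy)-3-[(tert-butyldiphenylsilyloxy)methyl]-7-[(tert-butyldimethylsilyloxy)methyl]cycloocta-1,3,7-triene, via lithium dienolate 10 (not isolated)
Conditions: LiN(iPr)2 (1.1 equiv), THF, −78 °C; Me3SiCl, Et3N, −78 → 0 °C; non-aqueous work-up, used crude
Reagents that add atoms: chlorotrimethylsilane, C[Si](C)(C)Cl
Why: Kinetic deprotonation at C9, the only sp3 α-carbon of the ketone and allylic as well, followed by O-silylation (silyl enol ether formation). γ-Deprotonation at C3 should be slower with a hindered amide at −78 °C.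

Step 8
Reactants: 11 trimethylsilyl dienol ether; 12 trichloroacetyl chloride
Product: 13 rac-(1S,8S)-10,10-dichloro-3-[(tert-butyldimethylsilyloxy)methyl]-7-[(tert-butyldiphenylsilyloxy)methyl]-1-(trimethylsilyloxy)bicyclo[6.2.0]deca-2,6-dien-9-one
Conditions: Zn–Cu couple, Et2O/DME (4:1), 0 → 15 °C, slow addition of 12; cold filtration
Reagents that add atoms: none
Why: Thermal [2+2] cycloaddition of dichloroketene (formed in the flask) to a silyl enol ether. C6=C9 is the most electron-rich π bond of the twisted triene; C9 attacks the ketene carbonyl carbon and the CCl2 carbon closes on the oxygen-stabilised C6, and suprafacial addition to a ring-cis alkene gives the cis fusion. The adduct is a cis-1,2-dialkenylcyclobutane that could undergo Cope rearrangement, so it is kept at or below room temperature.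

Step 9
Reactants: 13 dichlorocyclobutanone
Product: 14 rac-(1S,8S)-3-[(tert-butyldimethylsilyloxy)methyl]-7-[(tert-butyldiphenylsilyloxy)methyl]-1-(trimethylsilyloxy)bicyclo[6.2.0]deca-2,6-dien-9-one
Conditions: Zn dust, AcOH, TMEDA, EtOH, 0 °C
Reagents that add atoms: none
Why: Reductive removal of both α-chlorines by zinc through zinc enolates that acetic acid protonates at once. The amine buffer should keep the tertiary TMS ether and the ring fusion intact.

Step 10
Reactants: 14 cis-fused siloxycyclobutanone
Product: 17 9-[(tert-butyldimethylsilyloxy)methyl]-5-[(tert-butyldiphenylsilyloxy)methyl]cyclodeca-5,9-diene-1,3-dione, via cyclobutanolate 15 (not isolated), via ring-opened enolate 16 (not isolated)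
Conditions: Bu4NF (1.1 equiv), AcOH (1.3 equiv), THF, −40 → 0 °C
Reagents that add atoms: none
Why: Fluoride attacks the trimethylsilyl group and frees the C6 alkoxide 15, which is β to the C8 carbonyl inside a strained four-membered ring. Retro-aldol fragmentation follows: the C6=O π bond forms as the C6–C9 σ bond breaks and the C8 carbonyl takes up the electrons as enolate 16; the closest known reaction is the desilylative opening of ketene–silyl enol ether adducts, which enlarges cycloalkanones to cycloalkane-1,3-diones by two carbons. No ring is closed by bond formation: the ten-membered ring appears because the cleaved bond is the shared zero-atom bridge of the four- and eight-membered rings, and cyclobutanone strain drives the cleavage. No stereocentre is created; C6 and C9 become a carbonyl carbon and a CH2, 17 is achiral, and both alkenes keep the cis geometry the eight-membered ring imposed. The selectivity needed is C6–C9 over C6–C7 cleavage: the charge developing at C9 is enolate-stabilised and allylic to C10=C1, whereas C7 would be an unstabilised primary enolate carbon, and the prior removal of the chlorines in step 9 is what closes the C7 pathway. Acetic acid protonates the extended enolate at C9 (kinetic α-protonation) before it can add across the ring to C4 of the new C4=C5–C6=O enone; the product then rests as the 1,3-dione whose acidic site is C7, so C10=C1 is not drawn into conjugation. One equivalent of buffered fluoride below 0 °C should remove the tertiary TMS ether far faster than the primary TBS and TBDPS ethers. The low temperature also excludes Cope or oxy-Cope bonding between C1 and C4, which would have to create a new four-membered ring.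

Step 11
Reactants: 17 ten-membered 6,8-dione; 18 methyl bromoacetate
Product: 19 methyl 15-(tert-butyldimethylsilyloxy)-14-(tert-butyldiphenylsilyloxy)-6,8-dioxo-13-norgermacra-1(10),4-dien-12-oate
Conditions: K2CO3 (1.5 equiv), acetone, 0 °C → rt; 18 (1.0 equiv)
Reagents that add atoms: none
Why: C-alkylation of the 1,3-dione enolate at C7 with an α-halo ester. The ten-membered dione can form a U-shaped potassium chelate like an open-chain β-diketone, which favours C- over O-alkylation, and one equivalent of 18 limits double alkylation. C7 becomes a stereocentre but remains labile.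

Step 12
Reactants: 19 alkylated dione
Product: 21 (6R,7S)-15-(tert-butyldimethylsilyloxy)-14-(tert-butyldiphenylsilyloxy)-8-oxo-13-norgermacra-1(10),4-dien-12,6-olide, via hydroxy keto ester 20 (not isolated)
Conditions: RuCl[(S,S)-TsDPEN](p-cymene) (2 mol %), HCO2H/Et3N (5:2), EtOAc, 0 °C → rt; then PPTS (cat.), CH2Cl2, rt
Reagents that add atoms: none
Why: Noyori-type asymmetric transfer hydrogenation with dynamic kinetic resolution: C7 epimerises through the 1,3-dicarbonyl enol while the catalyst reduces the alkenyl ketone C6. The alkenyl group takes the place of the aryl group in the usual CH–π model, so the (S,S) ligand should give 6R, and the syn mode known for α-alkyl β-dicarbonyl compounds places C11 and O6 syn (7S here only because C8=O outranks C6). The hydroxy ester then closes onto O6, the only hydroxyl present, to the trans-fused lactone.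

Step 13
Reactants: 21 keto lactone
Product: 22 (6R,7R,8R)-15-(tert-butyldimethylsilyloxy)-14-(tert-butyldiphenylsilyloxy)-8-hydroxy-13-norgermacra-1(10),4-dien-12,6-olide
Conditions: (S)-2-methyl-CBS-oxazaborolidine (0.5 equiv), catecholborane (2 equiv), PhMe/CH2Cl2, −78 °C; MeOH, pH 7 buffer
Reagents that add atoms: none
Why: Corey–Bakshi–Shibata reduction. With the branched C7 as the large and C9H2 as the small substituent the (S)-oxazaborolidine should deliver hydride to give 8R (8-hydroxyl anti to O6); reagent control is used because the ring offers no reliable facial bias. Catecholborane at −78 °C should leave the lactone and both alkenes untouched.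

Step 14
Reactants: 22 hydroxy lactone; 23 dimethylmethyleneiminium iodide
Product: 27 (6R,7R,8R)-15-(tert-butyldimethylsilyloxy)-14-(tert-butyldiphenylsilyloxy)-8-hydroxygermacra-1(10),4,11(13)-trien-12,6-olide, via dilithium alkoxide enolate 24 (not isolated), via Mannich base 25 (not isolated), via quaternary ammonium iodide 26 (not isolated)
Conditions: LiN(iPr)2 (2.3 equiv), THF, −78 °C; 23 (3 equiv), −78 → −20 °C; AcOH, −40 °C; then MeI, MeOH, rt; NaHCO3 (aq), CH2Cl2, rt
Reagents that add atoms: none
Why: Eschenmoser methylenation: the dianion reacts at C11 in a Mannich reaction, N-methylation and mild base then eliminate trimethylamine to give the exocyclic alkene. C6, C7 and C8 are not involved, and the cold acidic quench is meant to prevent the 8-alkoxide from relactonising.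

Step 15
Reactants: 27 α-methylene lactone bis(silyl ether)
Product: 28 (6R,7R,8R)-14-(tert-butyldiphenylsilyloxy)-8,15-dihydroxygermacra-1(10),4,11(13)-trien-12,6-olide
Conditions: CSA (10 mol %), MeOH/CH2Cl2 (1:1), 0 °C
Reagents that add atoms: none
Why: Acid-catalysed methanolysis cleaves a primary TBS ether far faster than a TBDPS ether. The lactone and the exocyclic enoate should be stable to catalytic acid at 0 °C.

Step 16
Reactants: 28 diol; 29 acetic anhydride
Product: 30 (6R,7R,8R)-15-acetoxy-14-(tert-butyldiphenylsilyloxy)-8-hydroxygermacra-1(10),4,11(13)-trien-12,6-olide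
Conditions: 29 (1.1 equiv), 2,4,6-collidine, CH2Cl2, −20 → 0 °C
Reagents that add atoms: none
Why: Acylation of the primary allylic hydroxyl. Without a nucleophilic catalyst and at low temperature the hindered secondary 8-hydroxyl beside the ring fusion should react much more slowly.

Step 17
Reactants: 30 acetate silyl ether
Product: 31 (6R,7R,8R)-15-acetoxy-8,14-dihydroxygermacra-1(10),4,11(13)-trien-12,6-olide
Conditions: HF·pyridine, pyridine, THF, 0 °C → rt
Reagents that add atoms: none
Why: Fluoride-mediated Si–O cleavage under buffered, weakly acidic conditions. These should neither hydrolyse or shift the acetate nor add to the α-methylene lactone, as unbuffered ammonium fluoride might.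

Step 18
Reactants: 31 diol acetate; 32 methacrylic anhydride
Product: 33 (6R,7R,8R)-15-acetoxy-8-hydroxy-14-(methacryloyloxy)germacra-1(10),4,11(13)-trien-12,6-olide (CNP0313792.2)
Conditions: 32 (1.1 equiv), Et3N, DMAP (5 mol %), CH2Cl2, −20 °C
Reagents that add atoms: none
Why: DMAP-catalysed acyl transfer to the primary C14 hydroxyl. The secondary 8-hydroxyl is slower, so one equivalent of anhydride at low temperature should give the target.

## Compound list

1 | cyclooctane-1,5-dione | O=C1CCCC(=O)CCC1 | starting material
2 | dilithium cycloocta-1,5-diene-1,5-bis(olate) | [Li+].[Li+].[O-]/C1=C/CC/C([O-])=C\CC1 | intermediate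
3 | cycloocta-1,5-diene-1,5-diyl bis(trifluoromethanesulfonate), ring-cis,cis | O=S(=O)(O/C1=C/CC/C(OS(=O)(=O)C(F)(F)F)=C\CC1)C(F)(F)F | intermediate
4 | (tributylstannyl)methanol | CCCC[Sn](CCCC)(CCCC)CO | starting material
5 | 5-(hydroxymethyl)cycloocta-1,5-dien-1-yl trifluoromethanesulfonate | OC/C1=C/CC/C(OS(=O)(=O)C(F)(F)F)=C\CC1 | intermediate
6 | 5-[(tert-butyldimethylsilyloxy)methyl]cycloocta-1,5-dien-1-yl trifluoromethanesulfonate | CC(C)(C)[Si](C)(C)OC/C1=C/CC/C(OS(=O)(=O)C(F)(F)F)=C\CC1 | intermediate
7 | 5-[(tert-butyldimethylsilyloxy)methyl]-7-oxocycloocta-1,5-dien-1-yl trifluoromethanesulfonate (ketone = C6) | CC(C)(C)[Si](C)(C)OC/C1=C/C(=O)C/C(OS(=O)(=O)C(F)(F)F)=C\CC1 | intermediate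
8 | 7-(hydroxymethyl)-3-[(tert-butyldimethylsilyloxy)methyl]cycloocta-2,6-dien-1-one | CC(C)(C)[Si](C)(C)OC/C1=C/C(=O)C/C(CO)=C\CC1 | intermediate
9 | 3-[(tert-butyldimethylsilyloxy)methyl]-7-[(tert-butyldiphenylsilyloxy)methyl]cycloocta-2,6-dien-1-one | CC(C)(C)[Si](C)(C)OC/C1=C/C(=O)C/C(CO[Si](c2ccccc2)(c2ccccc2)C(C)(C)C)=C\CC1 | intermediate
10 | lithium 3-[(tert-butyldiphenylsilyloxy)methyl]-7-[(tert-butyldimethylsilyloxy)methyl]cycloocta-1,3,7-trien-1-olate | [Li+].[O-]/C1=C/C(CO[Si](c2ccccc2)(c2ccccc2)C(C)(C)C)=C\CC/C(CO[Si](C)(C)C(C)(C)C)=C\1 | intermediate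
11 | 1-(trimethylsilyloxy)-3-[(tert-butyldiphenylsilyloxy)methyl]-7-[(tert-butyldimethylsilyloxy)methyl]cycloocta-1,3,7-triene, all ring-cis | C[Si](C)(C)O/C1=C/C(CO[Si](c2ccccc2)(c2ccccc2)C(C)(C)C)=C\CC/C(CO[Si](C)(C)C(C)(C)C)=C\1 | intermediate
12 | trichloroacetyl chloride | O=C(Cl)C(Cl)(Cl)Cl | starting material
13 | rac-(1S,8S)-10,10-dichloro-3-[(tert-butyldimethylsilyloxy)methyl]-7-[(tert-butyldiphenylsilyloxy)methyl]-1-(trimethylsilyloxy)bicyclo[6.2.0]deca-2,6-dien-9-one, cis-fused | C[Si](C)(C)O[C@]12C(Cl)(Cl)C(=O)[C@H]1/C(CO[Si](c3ccccc3)(c3ccccc3)C(C)(C)C)=C\CC/C(CO[Si](C)(C)C(C)(C)C)=C\2 | intermediate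
14 | rac-(1S,8S)-3-[(tert-butyldimethylsilyloxy)methyl]-7-[(tert-butyldiphenylsilyloxy)methyl]-1-(trimethylsilyloxy)bicyclo[6.2.0]deca-2,6-dien-9-one, cis-fused | C[Si](C)(C)O[C@]12CC(=O)[C@H]1/C(CO[Si](c3ccccc3)(c3ccccc3)C(C)(C)C)=C\CC/C(CO[Si](C)(C)C(C)(C)C)=C\2 | intermediate
15 | tetrabutylammonium alkoxide of the desilylated cyclobutanone (C6–O−), cis-fused, racemic | CCCC[N+](CCCC)(CCCC)CCCC.[O-][C@]12CC(=O)[C@H]1/C(CO[Si](c3ccccc3)(c3ccccc3)C(C)(C)C)=C\CC/C(CO[Si](C)(C)C(C)(C)C)=C\2 | intermediate
16 | tetrabutylammonium C8 enolate (C8=C9) of the ring-opened ten-membered dione | CCCC[N+](CCCC)(CCCC)CCCC.O=C1CC([O-])=C/C(CO[Si](c2ccccc2)(c2ccccc2)C(C)(C)C)=C\CC/C(CO[Si](C)(C)C(C)(C)C)=C\1 | intermediate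
17 | 9-[(tert-butyldimethylsilyloxy)methyl]-5-[(tert-butyldiphenylsilyloxy)methyl]cyclodeca-5,9-diene-1,3-dione, ring-cis,cis, achiral (C6,C8-dione) | O=C1CC(=O)C/C(CO[Si](c2ccccc2)(c2ccccc2)C(C)(C)C)=C\CC/C(CO[Si](C)(C)C(C)(C)C)=C\1 | intermediate
18 | methyl bromoacetate | COC(=O)CBr | starting material
19 | methyl 15-(tert-butyldimethylsilyloxy)-14-(tert-butyldiphenylsilyloxy)-6,8-dioxo-13-norgermacra-1(10),4-dien-12-oate, racemic and labile at C7 | COC(=O)CC1C(=O)C/C(CO[Si](c2ccccc2)(c2ccccc2)C(C)(C)C)=C\CC/C(CO[Si](C)(C)C(C)(C)C)=C\C1=O | intermediate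
20 | methyl (6R,7S)-15-(tert-butyldimethylsilyloxy)-14-(tert-butyldiphenylsilyloxy)-6-hydroxy-8-oxo-13-norgermacra-1(10),4-dien-12-oate | CC(C)(C)[Si](c1ccccc1)(c1ccccc1)OC/C1=C/CC/C(CO[Si](C)(C)C(C)(C)C)=C\[C@@H](O)[C@H](CC(=O)OC)C(=O)C1 | intermediate
21 | (6R,7S)-15-(tert-butyldimethylsilyloxy)-14-(tert-butyldiphenylsilyloxy)-8-oxo-13-norgermacra-1(10),4-dien-12,6-olide, trans-fused lactone | CC(C)(C)[Si](c1ccccc1)(c1ccccc1)OC/C1=C/CC/C(CO[Si](C)(C)C(C)(C)C)=C\[C@H]2OC(=O)C[C@@H]2C(=O)C1 | intermediate
22 | (6R,7R,8R)-15-(tert-butyldimethylsilyloxy)-14-(tert-butyldiphenylsilyloxy)-8-hydroxy-13-norgermacra-1(10),4-dien-12,6-olide | CC(C)(C)[Si](c1ccccc1)(c1ccccc1)OC/C1=C/CC/C(CO[Si](C)(C)C(C)(C)C)=C\[C@H]2OC(=O)C[C@@H]2[C@H](O)C1 | intermediate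
23 | dimethylmethyleneiminium iodide | C=[N+](C)C.[I-] | starting material
24 | dilithium 8-alkoxide and lactone enolate of 22 | [Li+].[Li+].CC(C)(C)[Si](c1ccccc1)(c1ccccc1)OC/C1=C/CC/C(CO[Si](C)(C)C(C)(C)C)=C\[C@H]2OC([O-])=C[C@@H]2[C@H]([O-])C1 | intermediate
25 | (6R,7R,8R)-13-(dimethylamino)-15-(tert-butyldimethylsilyloxy)-14-(tert-butyldiphenylsilyloxy)-8-hydroxygermacra-1(10),4-dien-12,6-olide, C11 epimers | CC(C)(C)[Si](c1ccccc1)(c1ccccc1)OC/C1=C/CC/C(CO[Si](C)(C)C(C)(C)C)=C\[C@H]2OC(=O)C(CN(C)C)[C@@H]2[C@H](O)C1 | intermediate
26 | 13-(trimethylammonio) analogue of 25, iodide | [I-].CC(C)(C)[Si](c1ccccc1)(c1ccccc1)OC/C1=C/CC/C(CO[Si](C)(C)C(C)(C)C)=C\[C@H]2OC(=O)C(C[N+](C)(C)C)[C@@H]2[C@H](O)C1 | intermediate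
27 | (6R,7R,8R)-15-(tert-butyldimethylsilyloxy)-14-(tert-butyldiphenylsilyloxy)-8-hydroxygermacra-1(10),4,11(13)-trien-12,6-olide | CC(C)(C)[Si](c1ccccc1)(c1ccccc1)OC/C1=C/CC/C(CO[Si](C)(C)C(C)(C)C)=C\[C@H]2OC(=O)C(=C)[C@@H]2[C@H](O)C1 | intermediate
28 | (6R,7R,8R)-14-(tert-butyldiphenylsilyloxy)-8,15-dihydroxygermacra-1(10),4,11(13)-trien-12,6-olide | CC(C)(C)[Si](c1ccccc1)(c1ccccc1)OC/C1=C/CC/C(CO)=C\[C@H]2OC(=O)C(=C)[C@@H]2[C@H](O)C1 | intermediate
29 | acetic anhydride | CC(=O)OC(C)=O | starting material
30 | (6R,7R,8R)-15-acetoxy-14-(tert-butyldiphenylsilyloxy)-8-hydroxygermacra-1(10),4,11(13)-trien-12,6-olide | CC(C)(C)[Si](c1ccccc1)(c1ccccc1)OC/C1=C/CC/C(COC(C)=O)=C\[C@H]2OC(=O)C(=C)[C@@H]2[C@H](O)C1 | intermediate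
31 | (6R,7R,8R)-15-acetoxy-8,14-dihydroxygermacra-1(10),4,11(13)-trien-12,6-olide | OC/C1=C/CC/C(COC(C)=O)=C\[C@H]2OC(=O)C(=C)[C@@H]2[C@H](O)C1 | intermediate
32 | methacrylic anhydride | C=C(C)C(=O)OC(=O)C(C)=C | starting material
33 | (6R,7R,8R)-15-acetoxy-8-hydroxy-14-(methacryloyloxy)germacra-1(10),4,11(13)-trien-12,6-olide, both ring double bonds cis, trans-fused lactone | C=C(C)C(=O)OC/C1=C/CC/C(COC(C)=O)=C\[C@H]2OC(=O)C(=C)[C@@H]2[C@H](O)C1 | target

## Step count and least certain steps

Total: 18 steps. Longest linear sequence: 18 steps (fully linear from 1; 4 is used twice).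

Step 10 (key step).
- What may go wrong: addition of the ring-opened enolate across the ring to C4 of the new enone, migration of C10=C1 into conjugation by protonation at C1, competing C6–C7 cleavage, or loss of the primary TBS ether. The intermediate is at once a dienolate and an enone held face to face in a medium ring.
- Fallback (sets out from 14, returns at 17): remove fluoride and enolates from the process. Methanolysis of the TMS ether with citric acid in methanol at 0 °C should give the free cis-fused 1-hydroxybicyclo[6.2.0]decadienone F1. F1 is then opened by acid-catalysed retro-aldol cleavage through the neutral enol (PPTS, CH2Cl2, 0 °C to rt), so that C9 is protonated as it forms and 17 results.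

Step 1.
- What may go wrong: the second enolisation running into the same three-carbon bridge as the first, which gives the 1,4-diene ditriflate. There is no strong bias, and the skipped diene is if anything the more stable cyclooctadiene.
- Fallback (sets out from 1, returns at 7): the isomer is used instead of discarded. Cycloocta-1,4-diene-1,5-diyl bis(trifluoromethanesulfonate) F2 is monocoupled with 4 as in step 2 to the alcohol F3 and silylated to the TBS ether F4. Its doubly allylic C6 methylene is oxidised (Rh2(cap)4, t-BuOOH) to the cross-conjugated dienone triflate F5. LiN(iPr)2 at −78 °C then removes a γ-proton at C1, on the triflate side where the dienolate is inductively stabilised. Kinetic protonation at C9 with acetic acid at −78 °C moves C9=C10 to C10=C1 and delivers 7.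

Step 4.
- What may go wrong: hydrogen abstraction at C3 or at the silyloxymethylene C15 instead of C6, or over-oxidation to an ene-dione. All three C–H types are allylic to the same alkene.
- Fallback (sets out from 6, returns at 7): a regiodefined transposition. mCPBA epoxidises only the electron-rich C4=C5 bond to the cis-epoxide F6. Sodium phenylselenide (PhSeSePh, NaBH4, EtOH) opens it at the less hindered C5 to the trans hydroxy selenide F7. H2O2 oxidation and syn-elimination, which can only run toward C6, give the tertiary allylic alcohol F8. Babler–Dauben oxidative 1,3-transposition with 4-acetamido-2,2,6,6-tetramethyl-1-oxopiperidinium tetrafluoroborate then gives 7.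

Step 8.
- What may go wrong: cycloaddition at C10=C1 (C1 is the vinylogous nucleophilic terminus of the siloxydiene), cleavage of the TMS enol ether by zinc chloride, or Cope rearrangement of the adduct on warming.
- Fallback (sets out from 7, returns at 14): postpone the C14 arm so that C10=C1 still carries the triflate and cannot compete. 7 is converted as in step 7 into the trimethylsilyl dienol ether triflate F9. Dichloroketene gives the dichlorocyclobutanone triflate F10 and zinc dechlorination the cyclobutanone triflate F11. Stille hydroxymethylation with 4 at rt (Pd2(dba)3, P(2-furyl)3, LiCl, NMP) gives the hydroxymethyl cyclobutanone F12, and TBDPSCl with imidazole returns 14.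

Step 12.
- What may go wrong: hydride delivery to C8 instead of C6, conjugate reduction of the enone, or an anti instead of syn outcome at C6/C7. The two ketones share the same branched neighbour and differ only in the alkenyl group.
- Fallback (sets out from 19, returns at 21): change the catalyst class. A panel of nicotinamide-dependent ketoreductases with glucose and glucose dehydrogenase recycling at pH 7 is screened for the enzyme that reduces C6 of the rapidly epimerising dione to 20, which is closed to 21 with PPTS. No new compound is made.

Step 13.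
- What may go wrong: poor facial selectivity, because the oxazaborolidine must tell a branched CH from an allylic CH2 and may be mismatched with the ring, or β-elimination of the lactone oxygen from the β-acyloxy ketone.
- Fallback (sets out from 17, returns at 22): let C8 depend on C6 instead of on a reagent. 17 is alkylated with tert-butyl bromoacetate to the tert-butyl ester dione F13, whose ester does not lactonise. Transfer hydrogenation as in step 12 gives the hydroxy ketone F14. Evans–Saksena reduction (Me4NBH(OAc)3, MeCN/AcOH, −30 °C) delivers hydride from the C6-bound borate and gives the 6,8-anti diol F15. Trifluoroacetic acid in CH2Cl2 at 0 °C cleaves the tert-butyl ester and closes the lactone; the trans-fused ring on O6 is expected to be preferred over the cis-fused ring on O8, giving 22.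

## Further compounds

F1 | step 10 | rac-(1S,8S)-1-hydroxy-3-[(tert-butyldimethylsilyloxy)methyl]-7-[(tert-butyldiphenylsilyloxy)methyl]bicyclo[6.2.0]deca-2,6-dien-9-one, cis-fused | O[C@]12CC(=O)[C@H]1/C(CO[Si](c3ccccc3)(c3ccccc3)C(C)(C)C)=C\CC/C(CO[Si](C)(C)C(C)(C)C)=C\2
F2 | step 1 | cycloocta-1,4-diene-1,5-diyl bis(trifluoromethanesulfonate), ring-cis,cis | O=S(=O)(O/C1=C/C/C=C(/OS(=O)(=O)C(F)(F)F)CCC1)C(F)(F)F
F3 | step 1 | 5-(hydroxymethyl)cycloocta-1,4-dien-1-yl trifluoromethanesulfonate | OC/C1=C/C/C=C(/OS(=O)(=O)C(F)(F)F)CCC1
F4 | step 1 | 5-[(tert-butyldimethylsilyloxy)methyl]cycloocta-1,4-dien-1-yl trifluoromethanesulfonate | CC(C)(C)[Si](C)(C)OC/C1=C/C/C=C(/OS(=O)(=O)C(F)(F)F)CCC1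
F5 | step 1 | 5-[(tert-butyldimethylsilyloxy)methyl]-3-oxocycloocta-1,4-dien-1-yl trifluoromethanesulfonate | CC(C)(C)[Si](C)(C)OC/C1=C/C(=O)/C=C(/OS(=O)(=O)C(F)(F)F)CCC1
F6 | step 4 | 1-[(tert-butyldimethylsilyloxy)methyl]-9-oxabicyclo[6.1.0]non-4-en-5-yl trifluoromethanesulfonate, cis-epoxide at C4–C5, racemic | CC(C)(C)[Si](C)(C)OC[C@]12O[C@H]1CC/C(OS(=O)(=O)C(F)(F)F)=C\CC2
F7 | step 4 | 5-hydroxy-5-[(tert-butyldimethylsilyloxy)methyl]-6-(phenylselanyl)cyclooct-1-en-1-yl trifluoromethanesulfonate, hydroxyl and selenide trans, racemic | CC(C)(C)[Si](C)(C)OC[C@]1(O)[C@H]([Se]c2ccccc2)CC/C(OS(=O)(=O)C(F)(F)F)=C\CC1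
F8 | step 4 | 5-hydroxy-5-[(tert-butyldimethylsilyloxy)methyl]cycloocta-1,6-dien-1-yl trifluoromethanesulfonate, ring-cis,cis, racemic | CC(C)(C)[Si](C)(C)OCC1(O)/C=C\C/C(OS(=O)(=O)C(F)(F)F)=C\CC1
F9 | step 8 | 5-[(tert-butyldimethylsilyloxy)methyl]-7-(trimethylsilyloxy)cycloocta-1,5,7-trien-1-yl trifluoromethanesulfonate | C[Si](C)(C)O/C1=C/C(OS(=O)(=O)C(F)(F)F)=C\CC/C(CO[Si](C)(C)C(C)(C)C)=C\1
F10 | step 8 | 10,10-dichloro-3-[(tert-butyldimethylsilyloxy)methyl]-9-oxo-1-(trimethylsilyloxy)bicyclo[6.2.0]deca-2,6-dien-7-yl trifluoromethanesulfonate, cis-fused, racemic | C[Si](C)(C)O[C@]12C(Cl)(Cl)C(=O)[C@H]1/C(OS(=O)(=O)C(F)(F)F)=C\CC/C(CO[Si](C)(C)C(C)(C)C)=C\2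
F11 | step 8 | 3-[(tert-butyldimethylsilyloxy)methyl]-9-oxo-1-(trimethylsilyloxy)bicyclo[6.2.0]deca-2,6-dien-7-yl trifluoromethanesulfonate, cis-fused, racemic | C[Si](C)(C)O[C@]12CC(=O)[C@H]1/C(OS(=O)(=O)C(F)(F)F)=C\CC/C(CO[Si](C)(C)C(C)(C)C)=C\2
F12 | step 8 | 7-(hydroxymethyl)-3-[(tert-butyldimethylsilyloxy)methyl]-1-(trimethylsilyloxy)bicyclo[6.2.0]deca-2,6-dien-9-one, cis-fused, racemic | C[Si](C)(C)O[C@]12CC(=O)[C@H]1/C(CO)=C\CC/C(CO[Si](C)(C)C(C)(C)C)=C\2
F0 | step 12 | none | none
F13 | step 13 | tert-butyl 15-(tert-butyldimethylsilyloxy)-14-(tert-butyldiphenylsilyloxy)-6,8-dioxo-13-norgermacra-1(10),4-dien-12-oate, labile at C7 | CC(C)(C)OC(=O)CC1C(=O)C/C(CO[Si](c2ccccc2)(c2ccccc2)C(C)(C)C)=C\CC/C(CO[Si](C)(C)C(C)(C)C)=C\C1=O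
F14 | step 13 | tert-butyl (6R,7S)-15-(tert-butyldimethylsilyloxy)-14-(tert-butyldiphenylsilyloxy)-6-hydroxy-8-oxo-13-norgermacra-1(10),4-dien-12-oate | CC(C)(C)[Si](c1ccccc1)(c1ccccc1)OC/C1=C/CC/C(CO[Si](C)(C)C(C)(C)C)=C\[C@@H](O)[C@H](CC(=O)OC(C)(C)C)C(=O)C1
F15 | step 13 | tert-butyl (6R,7R,8R)-15-(tert-butyldimethylsilyloxy)-14-(tert-butyldiphenylsilyloxy)-6,8-dihydroxy-13-norgermacra-1(10),4-dien-12-oate | CC(C)(C)[Si](c1ccccc1)(c1ccccc1)OC/C1=C/CC/C(CO[Si](C)(C)C(C)(C)C)=C\[C@@H](O)[C@H](CC(=O)OC(C)(C)C)[C@H](O)C1
A1 | alternative 1 | methyl (2S,3S)-2-[(4-methoxybenzyloxy)methyl]-5-oxooxolane-3-carboxylate, trans | COc1ccc(COC[C@H]2OC(=O)C[C@@H]2C(=O)OC)cc1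
A2 | alternative 1 | dimethyl 2-[2-(4-methoxybenzyloxy)acetyl]butanedioate, racemic | COc1ccc(COCC(=O)C(CC(=O)OC)C(=O)OC)cc1
A3 | alternative 2 | 14-(4-methoxybenzyloxy)-15-(tert-butyldiphenylsilyloxy)-8-(tert-butyldimethylsilyloxy)-13-norgermacra-1(10),4-dien-12,6-olide, configuration at C6, C7 and C8 as in the target | COc1ccc(COC/C2=C/CC/C(CO[Si](c3ccccc3)(c3ccccc3)C(C)(C)C)=C\[C@H]3OC(=O)C[C@@H]3[C@H](O[Si](C)(C)C(C)(C)C)C2)cc1
A4 | alternative 3 | allyl 15-(tert-butyldiphenylsilyloxy)-8-(tert-butyldimethylsilyloxy)-12-oxo-12,6-epoxy-13-norgermacra-1(10),4-dien-14-oate (ten-membered C14 allyl ester with the 12,6-lactone), configuration at C6, C7 and C8 as in the target | C=CCOC(=O)/C1=C/CC/C(CO[Si](c2ccccc2)(c2ccccc2)C(C)(C)C)=C\[C@H]2OC(=O)C[C@@H]2[C@H](O[Si](C)(C)C(C)(C)C)C1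
A5 | alternative 3 | D-arabinose (open-chain form) | O=C[C@@H](O)[C@H](O)[C@H](O)CO
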